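## Structural features

The target is a 2-arylbenzofuran without any stereocentre: ring A (C3a–C7a) is fused to the furan ring, and ring B is joined to C2 by a single aryl–heteroaryl bond. Ring A carries a hydroxyl on C6 and a 3-methylbut-2-enyl (prenyl) chain on the neighbouring C5, so C4 and C7 are its only unsubstituted positions. The furan ring carries a methoxy group on C3. Ring B has a free hydroxyl ortho (C2') and a methoxy group para (C4') to the bond to C2. Two of the four oxygens on sp2 carbon are methylated and two are free, so each oxygen has to be told apart at some stage. The fragile parts are the prenyl olefin next to a free phenol (acid closes it to a chroman; electrophiles and hydrogenation destroy it), the electron-rich 3-methoxybenzofuran (an aromatic enol ether), and any benzofuran-3(2H)-one intermediate, which autoxidizes at C2. The real difficulty is the regiochemistry of ring A, a 1,2,4,5-tetrasubstituted benzene whose prenyl group is hard to place by substitution on a resorcinol. The key step uses the fact that the C6 hydroxyl is para to C3a with prenyl beside it: this is the pattern left when a furan with an acyl group on its C2 and prenyl on its C4 adds an alkyne across C2 and C5 and the bridging oxygen stays on the former furan C5, which is C6 of ring A.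

## Logic of the disconnections

21 from 20. The O–Si bond at C6 and the O–CH2 acetal bond at C2' are cut. Both phenols must be masked while the C3 oxygen is methylated, and both masks are chosen to fall to fluoride so that no acid meets the prenyl group beside a free phenol. The gain is that the four oxygens become distinguishable. The demand is that one basic operation cleaves an aryl silyl ether and an aryl SEM ether together.

20 from 18. The O–CH3 bond at C3 is cut. The aromatic furan ring is the methyl enol ether of a benzofuran-3(2H)-one, which is exactly the ring that the key step delivers. The gain is that furan aromaticity no longer has to be built directly. The demand is O-alkylation, not C2-alkylation, of an ambident enolate.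

18 from 17. The O–Si bond at C6 is cut. The C6 phenol is more acidic than C2–H and would be methylated first, so it is capped. The demand is silylation of the phenol without silylation of the enol.

17 from 15. The C3a–C7a and C6–C7 bonds are cut. This removes ring A and the furanone ring together and replaces a tetrasubstituted benzene by a 2,4-disubstituted furan and a terminal alkyne. Prenyl at C5, hydrogen at C4 and C7 and oxygen at C6 are then fixed by connectivity alone. The demand is heavy: the cycloaddition must outrun the thermal and acid-induced decay of a benzylic ynol ether, and the oxygen bridge must open towards C6.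

15 from 12. No skeletal bond is cut; the C≡C–H of the ynol ether is traced back to a ClC=CHCl unit. The ynol ether is the most fragile group of the route and is therefore made last, immediately before use, from its most robust precursor. The demand is that n-BuLi acts in the presence of a ketone, which is met by storing the ketone as its enolate.

12 from 11. The C3 carbonyl is exchanged for two C–S bonds. Thioacetal cleavage is an electrophilic process that no ynol ether would survive, so the ketone is unmasked while the alkyne is still a dichlorovinyl ether. The demand is a cleavage that spares the prenyl olefin, the furan and the SEM group.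

11 from 8 and 9. The O1–C7a bond (the O–vinyl bond) is cut. The two carbons that become C7 and C7a then come from a bulk chemical. The demand is a potassium alkoxide next to the ortho oxygen of ring B. A silyl ether there would migrate to the alkoxide, so that oxygen carries an acetal, and the future ketone must be a thioacetal.

8 from 4 and 6. The C2–C3 bond is cut. This is the most convergent cut, joining the ring B half to the furan half with acyl-anion polarity on the furan side. The demand is deprotonation at the dithiane carbon and not at furan C5.

4 from 2 and 3, and 2 from 1. The furan C4–CH2 bond and the two C–S bonds are cut. The linear prenyl group is put on a commercial bromofuran by cross-coupling. The aldehyde is converted into the thioacetal first, because an allylboronate would add to a free aldehyde. The demand is coupling through the unhindered terminus of the allyl group.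

6 from 5. The O–CH2 bond of the acetal is cut, a simple protection of a commercial phenol.

## Other disconnections considered

Alternative 1: The cut is the O1–C7a bond of the furan ring. In the forward sense the α-methoxy ketone A2 (ring B acyl group at the future C2; methoxy and an ortho-brominated ring A at the future C3) is enolized by K3PO4, and the enolate oxygen is joined to the bromine-bearing carbon with CuI and N,N'-dimethylethylenediamine. The product is the bis(methoxymethyl) ether A1, two acetal cleavages from the target.
- In its favour: intramolecular copper-catalysed O-arylation of ketone enolates is an established route to benzofurans, so on precedent this plan is better than the chosen one. C-arylation would need a four-membered ring and cannot compete. The C3 methoxy group is in place before the ring closes, so the O- versus C-methylation question of the chosen endgame never arises; on that point it is also better.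
- Against it: every substituent of ring A (bromine, oxygen, prenyl and the benzylic carbon in a 1,2,4,5 relationship) must first be placed on a benzene ring by substitution chemistry, which the chosen plan avoids. The enolate is tetrasubstituted, doubly oxygenated and must have oxygen and ring A on the same side. The aryl bromide is electron-rich. A1 has to be unmasked with acid beside a prenyl group and an enol ether, where the chosen plan ends with fluoride.
- Comparison: structurally the alternative forms one bond and one ring against two bonds and two rings. Mechanistically it is the safer reaction. In step count the two are about equal, because what is saved at the end is spent on A2.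

Alternative 2: The cut removes ring A through the C4–C5, C6–C7 and C3a–C4 bonds, with C7–C7a arising from a 1,2-shift. In the forward sense, photolysis of the furyl diazomethyl ketone A4, which already carries ring B and the methoxy group, triggers a Wolff rearrangement. The siloxyalkyne A5 is added in a [2+2] sense, and four-electron ring opening followed by six-electron closure onto the furan (Danheiser benzannulation) should give the benzofuranol A3.
- In its favour: like the chosen plan it builds ring A from a furan and an alkyne, with prenyl and the C6 oxygen placed by the connectivity of A5, so on regiocontrol it is equal. The reaction type is known for heteroaryl diazoketones, so on precedent it is better. The C3 methoxy group is present from the start, so no enolate methylation is needed.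
- Against it: A3 has a hydroxyl on C4 that the target lacks; its removal (sulfonylation and reduction) costs two steps at a position crowded by the C3 methoxy and C5 prenyl groups. A4 needs a 2,3,5-trisubstituted 3-methoxyfuran whose own synthesis is long. A5 is sensitive. An electron-rich olefin is present during photolysis.
- Comparison: structurally the alternative closes one ring against two. Mechanistically it is better founded. In step economy it is worse by several steps.

Alternative 3: The cut takes out C2 as a one-carbon unit, through the C2–C3 and O1–C2 bonds. In the forward sense the benzylide generated from the sulfonium salt A8 and KN(SiMe3)2 attacks the carbonyl of the benzodioxinone A7, acetone leaves, and the liberated phenoxide displaces diphenyl sulfide at the same carbon to give the benzofuranone A6.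
- In its favour: the two halves are joined and the furanone is closed in one flask. A6 is the counterpart of the product of the chosen key step with the C6 oxygen already protected, so one protection step is saved, a point on which it is better. Both partners are stable and storable, whereas the chosen precursor is not, so on handling it is also better.
- Against it: once the first bond is formed, the carbon between sulfur and carbonyl is far more acidic than A8. Base or ylide is consumed and the carbonyl-stabilized ylide A9 results, whose carbon is no longer electrophilic; ring closure must wait for reprotonation. Benzylic sulfonium ylides are also prone to [2,3]-shifts. A7 again needs the full ring A pattern from arene chemistry. The methoxymethyl groups call for acid at the end.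
- Comparison: structurally the alternative makes two bonds and one ring against two bonds and two rings. In mechanistic certainty the two are about equal, both being extrapolations. In step economy the alternative is equal or slightly shorter if A7 is reached in three or four steps.

Key step: step 8

Remark on the chemistry: the atom mapping of the key step was checked (furan C2, C3, C4, C5 and the ring oxygen become C3a, C4, C5, C6 and the C6 oxygen; the alkyne carbons become C7a and C7), and the skeletons of precursor and product are consistent. Only the ring B protecting group (SEM in place of a silyl group) and the order of operations were changed. All compounds with a stereocentre at C2 are racemic and this centre is planar in 20 and 21, so no stereocontrol is needed. The commercial availability of F1, used only in a fallback, is assumed.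

## Route

Step 1
Reactants: 1 4-bromofuran-2-carbaldehyde
Product: 2 2-(4-bromofuran-2-yl)-1,3-dithiane
Conditions: HS(CH2)3SH, BF3·OEt2 (cat.), CH2Cl2, 0 °C
Reagents that add atoms: propane-1,3-dithiol, SCCCS
Why: Lewis-acid-catalysed dithioacetalization of an aryl aldehyde; it is placed first because the allylboronate 3 would add to a free aldehyde during the coupling, and the acceptor-substituted bromofuran tolerates BF3·OEt2 at 0 °C.

Step 2
Reactants: 2 2-(4-bromofuran-2-yl)-1,3-dithiane; 3 3-methylbut-2-enylboronic acid pinacol ester
Product: 4 2-[4-(3-methylbut-2-enyl)furan-2-yl]-1,3-dithiane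
Conditions: PdCl2(IPent)(3-chloropyridine) (cat.), KOH (aq.), THF, 70 °C
Reagents that add atoms: none
Why: Suzuki–Miyaura coupling of a heteroaryl bromide with an allylic boronate; the divalent palladium precatalyst is reduced to zerovalent palladium in the flask, and the very bulky carbene ligand (IPent = 1,3-bis[2,6-di(pentan-3-yl)phenyl]imidazol-2-ylidene) should make the allyl group eliminate through its unhindered CH2 terminus, so the linear prenyl isomer is expected. The thioacetal is stable to aqueous base.

Step 3
Reactants: 5 2-hydroxy-4-methoxybenzaldehyde
Product: 6 4-methoxy-2-{[2-(trimethylsilyl)ethoxy]methoxy}benzaldehyde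
Conditions: SEMCl, i-Pr2NEt, CH2Cl2, 0 °C → rt
Reagents that add atoms: 2-(trimethylsilyl)ethoxymethyl chloride (SEMCl), C[Si](C)(C)CCOCCl
Why: O-alkylation of the phenol with an α-chloro ether (Williamson type). An acetal is preferred to a silyl ether because step 5 generates a potassium alkoxide next to this oxygen and a silyl group would migrate to it; the SEM group cannot migrate, withstands KH and n-BuLi and is later removed by fluoride.

Step 4
Reactants: 4 2-[4-(3-methylbut-2-enyl)furan-2-yl]-1,3-dithiane; 6 4-methoxy-2-{[2-(trimethylsilyl)ethoxy]methoxy}benzaldehyde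
Product: 8 racemic (4-methoxy-2-{[2-(trimethylsilyl)ethoxy]methoxy}phenyl){2-[4-(3-methylbut-2-enyl)furan-2-yl]-1,3-dithian-2-yl}methanol, via lithiodithiane 7 (not isolated)
Conditions: n-BuLi, THF, −78 °C; then 6, −78 °C; H2O
Reagents that add atoms: none
Why: Corey–Seebach umpolung: at −78 °C n-BuLi removes the proton at dithiane C2 (acidified by two sulfur atoms and the furan ring) in preference to furan C5–H, and the carbanion adds to the aldehyde, forming C2–C3. The new carbinol centre is racemic and is lost later.

Step 5
Reactants: 8 racemic carbinol of step 4; 9 trichloroethylene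
Product: 11 racemic 2-[{[(E)-1,2-dichloroethenyl]oxy}(4-methoxy-2-{[2-(trimethylsilyl)ethoxy]methoxy}phenyl)methyl]-2-[4-(3-methylbut-2-enyl)furan-2-yl]-1,3-dithiane, via potassium alkoxide 10 (not isolated)
Conditions: KH, THF, 0 °C → rt; then 9, −50 °C → rt
Reagents that add atoms: none
Why: O-vinylation of an alkoxide by trichloroethylene: base-induced loss of HCl gives dichloroacetylene in the flask, the alkoxide adds, and anti protonation gives the E-1,2-dichlorovinyl ether; the method is known for hindered secondary alcohols. The dithiane keeps the future ketone inert to KH.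

Step 6
Reactants: 11 dichlorovinyl ether dithiane of step 5
Product: 12 racemic 2-{[(E)-1,2-dichloroethenyl]oxy}-2-(4-methoxy-2-{[2-(trimethylsilyl)ethoxy]methoxy}phenyl)-1-[4-(3-methylbut-2-enyl)furan-2-yl]ethanone
Conditions: MeI, CaCO3, MeCN/H2O (9:1), 45 °C
Reagents that add atoms: water, O
Why: Alkylative hydrolysis of the dithioacetal: S-methylation, ring opening to a furyl-stabilized thionium ion and hydration, with CaCO3 taking up the HI. It is done at this stage because the electron-poor dichlorovinyl ether, unlike the ynol ether to come, is inert to electrophiles; MeI leaves the prenyl olefin, the furan and the SEM group alone.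

Step 7
Reactants: 12 dichlorovinyloxy ketone of step 6
Product: 15 racemic 2-(ethynyloxy)-2-(4-methoxy-2-{[2-(trimethylsilyl)ethoxy]methoxy}phenyl)-1-[4-(3-methylbut-2-enyl)furan-2-yl]ethanone, via lithium enolate 13 (not isolated), via dilithio alkynyl ether enolate 14 (not isolated)
Conditions: LiN(SiMe3)2 (1.1 equiv), THF, −78 °C; n-BuLi (3.2 equiv), −78 °C; H2O (pH 7 buffer), −78 °C
Reagents that add atoms: none
Why: The ketone is first stored as its lithium enolate 13 (C2–H, flanked by carbonyl, aryl and oxygen, is by far the most acidic site), which n-BuLi cannot attack; n-BuLi then effects the usual dehydrochlorination of the dichlorovinyl ether to a chloroalkynyl ether and chlorine–lithium exchange to 14 (one further equivalent is taken up by the HN(SiMe3)2 formed). Cold neutral protonation returns the ketone and gives the terminal ynol ether, which is used at once.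

Step 8
Reactants: 15 racemic ynol ether ketone of step 7
Product: 17 racemic 6-hydroxy-2-(4-methoxy-2-{[2-(trimethylsilyl)ethoxy]methoxy}phenyl)-5-(3-methylbut-2-enyl)benzofuran-3(2H)-one, via oxanorbornadiene 16 (not isolated)
Conditions: PhMe (0.005 M, degassed), i-Pr2NEt (0.2 equiv), 110 °C
Reagents that add atoms: none
Why: Proposed new method: the acyl group lowers the LUMO of the furan diene and the alkoxy group raises the HOMO of the alkyne, so an inverse-demand intramolecular [4+2] cycloaddition is expected in which the nucleophilic alkyne terminus bonds to the electrophilic furan C5 (C6–C7) and the oxygen-bearing alkyne carbon bonds to furan C2 (C3a–C7a), giving 16; the closest known reaction type is the thermal intramolecular Diels–Alder reaction of furans with alkynes on a three-atom tether followed by isomerization of the 7-oxanorbornadiene to a phenol, which has not been shown for an ynol ether dienophile or a 2-acylfuran diene. Ring A is closed by the cycloaddition itself and becomes aromatic when the oxygen bridge opens; the furanone ring is closed in the same event, because the tether C3–C2–O1 spans the new C3a–C7a bond and makes a five-membered ring fused to the bicycle. No lasting stereocentre is created: C3a and C6 of 16 vanish on aromatization and C2 stays racemic. Two selectivities are needed. The first is cycloaddition ahead of the [3,3] shift of the benzylic ynol ether onto ring B (a retro-ene loss is excluded because the carbon on oxygen has no β-hydrogen); the acyl group on the benzylic carbon destabilizes the positive charge that the shift develops there, and the tether holds the alkyne over the furan. The second is the direction of bridge opening: heterolysis of C6–O can only revert, since C3a has no hydrogen to lose, whereas amine-assisted enolization of C3 towards C2 makes the C3a–O bond allylic and lets O1 and ring B push it out, after which loss of the C6 proton puts the hydroxyl on C6 and nowhere else. High dilution and the amine buffer keep the acidic phenol 17 from adding to unreacted ynol ether.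

Step 9
Reactants: 17 racemic benzofuranone of step 8
Product: 18 racemic 2-(4-methoxy-2-{[2-(trimethylsilyl)ethoxy]methoxy}phenyl)-5-(3-methylbut-2-enyl)-6-(triisopropylsilyloxy)benzofuran-3(2H)-one
Conditions: i-Pr3SiCl (1.05 equiv), imidazole, DMF, 0 °C → rt, argon
Reagents that add atoms: chlorotriisopropylsilane, CC(C)[Si](Cl)(C(C)C)C(C)C
Why: Imidazole-assisted silylation of a phenol; the C6 hydroxyl, para to the ketone, is far more acidic than the C2–H enol and should be silylated selectively with one equivalent, so that it cannot be methylated in step 10. Argon is used because 2-arylbenzofuran-3(2H)-ones autoxidize at C2.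

Step 10
Reactants: 18 racemic silyl ether of step 9
Product: 20 3-methoxy-2-(4-methoxy-2-{[2-(trimethylsilyl)ethoxy]methoxy}phenyl)-5-(3-methylbut-2-enyl)-6-(triisopropylsilyloxy)benzofuran, via potassium enolate 19 (not isolated)
Conditions: KN(SiMe3)2, THF/DMPU, −78 °C; Me2SO4, −78 → 0 °C
Reagents that add atoms: dimethyl sulfate, COS(=O)(=O)OC
Why: O-alkylation of an ambident enolate: 19 is the anion of an aromatic 3-hydroxybenzofuran, and such phenoxide-like anions, as free potassium salts in a dipolar medium, react with the hard electrophile Me2SO4 at oxygen; C2 is also shielded by the ortho-substituted ring B. The furan ring becomes aromatic and the C2 stereocentre disappears.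

Step 11
Reactants: 20 protected 3-methoxybenzofuran of step 10
Product: 21 5-methoxy-2-[6-hydroxy-3-methoxy-5-(3-methylbut-2-enyl)benzofuran-2-yl]phenol
Conditions: Bu4NF, H2N(CH2)2NH2, DMF, 60 °C; aq. NH4Cl
Reagents that add atoms: none
Why: Fluoride cleaves the aryl O–Si bond and attacks the silicon of the SEM group, whose fragmentation to Me3SiF, ethene and formaldehyde is eased by the phenoxide leaving group; ethylenediamine traps the formaldehyde so that the electron-rich phenoxides are not hydroxymethylated. No acid is used, which protects the prenyl group beside the free C6 hydroxyl.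

## Compound list

1 | 4-bromofuran-2-carbaldehyde | O=Cc1cc(Br)co1 | starting material
2 | 2-(4-bromofuran-2-yl)-1,3-dithiane | Brc1coc(C2SCCCS2)c1 | intermediate
3 | 3-methylbut-2-enylboronic acid pinacol ester | CC(C)=CCB1OC(C)(C)C(C)(C)O1 | starting material
4 | 2-[4-(3-methylbut-2-enyl)furan-2-yl]-1,3-dithiane | CC(C)=CCc1coc(C2SCCCS2)c1 | intermediate
5 | 2-hydroxy-4-methoxybenzaldehyde | COc1ccc(C=O)c(O)c1 | starting material
6 | 4-methoxy-2-{[2-(trimethylsilyl)ethoxy]methoxy}benzaldehyde | COc1ccc(C=O)c(OCOCC[Si](C)(C)C)c1 | intermediate
7 | 2-lithio-2-[4-(3-methylbut-2-enyl)furan-2-yl]-1,3-dithiane | [Li]C1(c2cc(CC=C(C)C)co2)SCCCS1 | intermediate (not isolated)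
8 | (4-methoxy-2-{[2-(trimethylsilyl)ethoxy]methoxy}phenyl){2-[4-(3-methylbut-2-enyl)furan-2-yl]-1,3-dithian-2-yl}methanol, racemic | COc1ccc(C(O)C2(c3cc(CC=C(C)C)co3)SCCCS2)c(OCOCC[Si](C)(C)C)c1 | intermediate
9 | trichloroethylene | ClC=C(Cl)Cl | starting material
10 | potassium alkoxide of 8, racemic | COc1ccc(C(O[K])C2(c3cc(CC=C(C)C)co3)SCCCS2)c(OCOCC[Si](C)(C)C)c1 | intermediate (not isolated)
11 | 2-[{[(E)-1,2-dichloroethenyl]oxy}(4-methoxy-2-{[2-(trimethylsilyl)ethoxy]methoxy}phenyl)methyl]-2-[4-(3-methylbut-2-enyl)furan-2-yl]-1,3-dithiane, racemic | COc1ccc(C(O/C(Cl)=C\Cl)C2(c3cc(CC=C(C)C)co3)SCCCS2)c(OCOCC[Si](C)(C)C)c1 | intermediate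
12 | 2-{[(E)-1,2-dichloroethenyl]oxy}-2-(4-methoxy-2-{[2-(trimethylsilyl)ethoxy]methoxy}phenyl)-1-[4-(3-methylbut-2-enyl)furan-2-yl]ethanone, racemic | COc1ccc(C(O/C(Cl)=C\Cl)C(=O)c2cc(CC=C(C)C)co2)c(OCOCC[Si](C)(C)C)c1 | intermediate
13 | lithium enolate of 12 (enolate geometry not defined) | COc1ccc(C(O/C(Cl)=C\Cl)=C(O[Li])c2cc(CC=C(C)C)co2)c(OCOCC[Si](C)(C)C)c1 | intermediate (not isolated)
14 | lithium enolate of the lithium alkynyl ether (dilithio form of 15; enolate geometry not defined) | COc1ccc(C(OC#C[Li])=C(O[Li])c2cc(CC=C(C)C)co2)c(OCOCC[Si](C)(C)C)c1 | intermediate (not isolated)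
15 | 2-(ethynyloxy)-2-(4-methoxy-2-{[2-(trimethylsilyl)ethoxy]methoxy}phenyl)-1-[4-(3-methylbut-2-enyl)furan-2-yl]ethanone, racemic | C#COC(C(=O)c1cc(CC=C(C)C)co1)c1ccc(OC)cc1OCOCC[Si](C)(C)C | intermediate
16 | 7-oxanorbornadiene cycloadduct of 15: oxygen bridge between C3a and C6, double bonds C4=C5 and C7=C7a, furanone ring fused at C3a–C7a; racemic, mixture of C2 epimers | O=C1C(c4ccc(OC)cc4OCOCC[Si](C)(C)C)OC2=CC3OC12C=C3CC=C(C)C | intermediate (not isolated)
17 | 6-hydroxy-2-(4-methoxy-2-{[2-(trimethylsilyl)ethoxy]methoxy}phenyl)-5-(3-methylbut-2-enyl)benzofuran-3(2H)-one, racemic | O=C1C(c2ccc(OC)cc2OCOCC[Si](C)(C)C)Oc2cc(O)c(CC=C(C)C)cc21 | intermediate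
18 | 2-(4-methoxy-2-{[2-(trimethylsilyl)ethoxy]methoxy}phenyl)-5-(3-methylbut-2-enyl)-6-(triisopropylsilyloxy)benzofuran-3(2H)-one, racemic | O=C1C(c2ccc(OC)cc2OCOCC[Si](C)(C)C)Oc2cc(O[Si](C(C)C)(C(C)C)C(C)C)c(CC=C(C)C)cc21 | intermediate
19 | potassium 2-(4-methoxy-2-{[2-(trimethylsilyl)ethoxy]methoxy}phenyl)-5-(3-methylbut-2-enyl)-6-(triisopropylsilyloxy)benzofuran-3-olate | [K]Oc1c(-c2ccc(OC)cc2OCOCC[Si](C)(C)C)oc2cc(O[Si](C(C)C)(C(C)C)C(C)C)c(CC=C(C)C)cc12 | intermediate (not isolated)
20 | 3-methoxy-2-(4-methoxy-2-{[2-(trimethylsilyl)ethoxy]methoxy}phenyl)-5-(3-methylbut-2-enyl)-6-(triisopropylsilyloxy)benzofuran | COc1c(-c2ccc(OC)cc2OCOCC[Si](C)(C)C)oc2cc(O[Si](C(C)C)(C(C)C)C(C)C)c(CC=C(C)C)cc12 | intermediate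
21 | 5-methoxy-2-[6-hydroxy-3-methoxy-5-(3-methylbut-2-enyl)benzofuran-2-yl]phenol | COc1ccc(-c2oc3cc(O)c(CC=C(C)C)cc3c2OC)c(O)c1 | target

## Step count and least certain steps

Total step count: 11. Longest linear sequence: 10 steps (1 → 2 → 4 → 8 → 11 → 12 → 15 → 17 → 18 → 20 → 21); step 3 is the side branch.

Step 8 (key step, proposed new method). The most likely failure is consumption of the ynol ether before cycloaddition: by [3,3] shift onto ring B, by addition of the enol oxygen or of the phenolic product to the alkyne, or simply because the acylfuran, which loses its conjugation in the transition state, reacts too slowly. The second risk is opening of the bridge at C6–O with skeletal rearrangement instead of return. If conversion is slow the temperature would be raised in xylenes before the plan is abandoned.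
Fallback: it sets out from 3 and 6, uses only known reaction types and gives up the furan as the source of ring A.
- Commercial 5-bromo-2,4-dihydroxybenzaldehyde F1 is silylated at the hydroxyl that is not hydrogen-bonded to the aldehyde (i-Pr3SiCl, imidazole) to 5-bromo-2-hydroxy-4-(triisopropylsilyloxy)benzaldehyde F2.
- Propane-1,3-dithiol and BF3·OEt2 give 2-[5-bromo-2-hydroxy-4-(triisopropylsilyloxy)phenyl]-1,3-dithiane F3.
- Coupling with 3 (catalyst of step 2, K3PO4 as base to spare the silyl ether) gives 2-[2-hydroxy-5-(3-methylbut-2-enyl)-4-(triisopropylsilyloxy)phenyl]-1,3-dithiane F4.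
- Its dianion (n-BuLi, 2 equiv) is added to 6 to give {2-[2-hydroxy-5-(3-methylbut-2-enyl)-4-(triisopropylsilyloxy)phenyl]-1,3-dithian-2-yl}(4-methoxy-2-{[2-(trimethylsilyl)ethoxy]methoxy}phenyl)methanol F5.
- An intramolecular Mitsunobu etherification (PPh3, DIAD) closes the O1–C2 bond to 2-(4-methoxy-2-{[2-(trimethylsilyl)ethoxy]methoxy}phenyl)-5-(3-methylbut-2-enyl)-6-(triisopropylsilyloxy)-2H-spiro[benzofuran-3,2'-[1,3]dithiane] F6.
- MeI/CaCO3 as in step 6 unmasks the ketone, and the route is rejoined at 18.

Step 7. The likely failures are incomplete enolization followed by addition of n-BuLi to the ketone, attack of the enolate oxygen on the chloroalkyne before chlorine–lithium exchange, and hydration of the ynol ether if the work-up is not kept neutral and cold.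
Fallback, from 12: NaBH4 (MeOH, 0 °C) reduces the ketone to 2-{[(E)-1,2-dichloroethenyl]oxy}-2-(4-methoxy-2-{[2-(trimethylsilyl)ethoxy]methoxy}phenyl)-1-[4-(3-methylbut-2-enyl)furan-2-yl]ethanol F7 (diastereomer mixture, of no consequence). n-BuLi (3.3 equiv, THF, −78 °C), which now meets only a lithium alkoxide, converts it into 2-(ethynyloxy)-2-(4-methoxy-2-{[2-(trimethylsilyl)ethoxy]methoxy}phenyl)-1-[4-(3-methylbut-2-enyl)furan-2-yl]ethanol F8. MnO2 in CH2Cl2, a neutral oxidant specific for the furyl carbinol, returns the route at 15.

Step 2. The likely failures are coupling through the tertiary allyl terminus (branched 1,1-dimethylallyl isomer) and slowing of the catalyst by the thioacetal sulfur.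
Fallback, from 1: Stille coupling with tributyl(3-methylbut-2-enyl)stannane and Pd(PPh3)4 (zerovalent palladium; DMF, 80 °C) uses an allylstannane that does not add to the free aldehyde and transfers mainly the linear group. It gives 4-(3-methylbut-2-enyl)furan-2-carbaldehyde F9. Thioacetalization under mild catalysis that spares the prenyl olefin (propane-1,3-dithiol, MgBr2·OEt2, Et2O) rejoins the route at 4.

Step 10. The likely failure is alkylation at C2 instead of oxygen, which would create a quaternary centre and block aromatization.
Fallback, from 18: trimethyl orthoformate and a catalytic amount of camphorsulfonic acid in MeOH convert the ketone into 3,3-dimethoxy-2-(4-methoxy-2-{[2-(trimethylsilyl)ethoxy]methoxy}phenyl)-5-(3-methylbut-2-enyl)-6-(triisopropylsilyloxy)-2,3-dihydrobenzofuran F10. On warming it loses methanol towards the only enolizable side and gives 20, so the ambident enolate is avoided altogether.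

Step 11. The likely failures are incomplete fragmentation of the aryl SEM ether at a temperature the product tolerates, and hydroxymethylation of the electron-rich rings if formaldehyde is not trapped fast enough.
Fallback, from 20: the SEM acetal is cleaved first by acid-catalysed methanolysis (pyridinium p-toluenesulfonate or dilute HCl in MeOH, 40 °C) while the C6 oxygen is still silylated, so that no free phenol stands beside the prenyl group and chroman formation is excluded. This gives 5-methoxy-2-[3-methoxy-5-(3-methylbut-2-enyl)-6-(triisopropylsilyloxy)benzofuran-2-yl]phenol F11. Bu4NF in THF at 0 °C then removes the silyl group and reaches 21.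

## Further compounds

F1 | step 8 | 5-bromo-2,4-dihydroxybenzaldehyde | O=Cc1cc(Br)c(O)cc1O
F2 | step 8 | 5-bromo-2-hydroxy-4-(triisopropylsilyloxy)benzaldehyde | O=Cc1cc(Br)c(O[Si](C(C)C)(C(C)C)C(C)C)cc1O
F3 | step 8 | 2-[5-bromo-2-hydroxy-4-(triisopropylsilyloxy)phenyl]-1,3-dithiane | Oc1cc(O[Si](C(C)C)(C(C)C)C(C)C)c(Br)cc1C1SCCCS1
F4 | step 8 | 2-[2-hydroxy-5-(3-methylbut-2-enyl)-4-(triisopropylsilyloxy)phenyl]-1,3-dithiane | CC(C)=CCc1cc(C2SCCCS2)c(O)cc1O[Si](C(C)C)(C(C)C)C(C)C
F5 | step 8 | {2-[2-hydroxy-5-(3-methylbut-2-enyl)-4-(triisopropylsilyloxy)phenyl]-1,3-dithian-2-yl}(4-methoxy-2-{[2-(trimethylsilyl)ethoxy]methoxy}phenyl)methanol, racemic | COc1ccc(C(O)C2(c3cc(CC=C(C)C)c(O[Si](C(C)C)(C(C)C)C(C)C)cc3O)SCCCS2)c(OCOCC[Si](C)(C)C)c1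
F6 | step 8 | 2-(4-methoxy-2-{[2-(trimethylsilyl)ethoxy]methoxy}phenyl)-5-(3-methylbut-2-enyl)-6-(triisopropylsilyloxy)-2H-spiro[benzofuran-3,2'-[1,3]dithiane], racemic | COc1ccc(C2Oc3cc(O[Si](C(C)C)(C(C)C)C(C)C)c(CC=C(C)C)cc3C23SCCCS3)c(OCOCC[Si](C)(C)C)c1
F7 | step 7 | 2-{[(E)-1,2-dichloroethenyl]oxy}-2-(4-methoxy-2-{[2-(trimethylsilyl)ethoxy]methoxy}phenyl)-1-[4-(3-methylbut-2-enyl)furan-2-yl]ethanol, racemic diastereomer mixture | COc1ccc(C(O/C(Cl)=C\Cl)C(O)c2cc(CC=C(C)C)co2)c(OCOCC[Si](C)(C)C)c1
F8 | step 7 | 2-(ethynyloxy)-2-(4-methoxy-2-{[2-(trimethylsilyl)ethoxy]methoxy}phenyl)-1-[4-(3-methylbut-2-enyl)furan-2-yl]ethanol, racemic diastereomer mixture | C#COC(C(O)c1cc(CC=C(C)C)co1)c1ccc(OC)cc1OCOCC[Si](C)(C)C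
F9 | step 2 | 4-(3-methylbut-2-enyl)furan-2-carbaldehyde | O=Cc1cc(CC=C(C)C)co1
F10 | step 10 | 3,3-dimethoxy-2-(4-methoxy-2-{[2-(trimethylsilyl)ethoxy]methoxy}phenyl)-5-(3-methylbut-2-enyl)-6-(triisopropylsilyloxy)-2,3-dihydrobenzofuran, racemic | COc1ccc(C2Oc3cc(O[Si](C(C)C)(C(C)C)C(C)C)c(CC=C(C)C)cc3C2(OC)OC)c(OCOCC[Si](C)(C)C)c1
F11 | step 11 | 5-methoxy-2-[3-methoxy-5-(3-methylbut-2-enyl)-6-(triisopropylsilyloxy)benzofuran-2-yl]phenol | COc1ccc(-c2oc3cc(O[Si](C(C)C)(C(C)C)C(C)C)c(CC=C(C)C)cc3c2OC)c(O)c1
A1 | alternative 1 | 3-methoxy-6-(methoxymethoxy)-2-[4-methoxy-2-(methoxymethoxy)phenyl]-5-(3-methylbut-2-enyl)benzofuran | COCOc1cc2oc(-c3ccc(OC)cc3OCOC)c(OC)c2cc1CC=C(C)C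
A2 | alternative 1 | 2-[2-bromo-4-(methoxymethoxy)-5-(3-methylbut-2-enyl)phenyl]-2-methoxy-1-[4-methoxy-2-(methoxymethoxy)phenyl]ethanone, racemic | COCOc1cc(Br)c(C(OC)C(=O)c2ccc(OC)cc2OCOC)cc1CC=C(C)C
A3 | alternative 2 | 3-methoxy-2-(4-methoxy-2-triisopropylsilyloxyphenyl)-5-(3-methylbut-2-enyl)-6-triisopropylsilyloxybenzofuran-4-ol | COc1ccc(-c2oc3cc(O[Si](C(C)C)(C(C)C)C(C)C)c(CC=C(C)C)c(O)c3c2OC)c(O[Si](C(C)C)(C(C)C)C(C)C)c1
A4 | alternative 2 | 2-diazo-1-[4-methoxy-5-(4-methoxy-2-triisopropylsilyloxyphenyl)furan-2-yl]ethanone | [N-]=[N+]=CC(=O)c1cc(OC)c(-c2ccc(OC)cc2O[Si](C(C)C)(C(C)C)C(C)C)o1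
A5 | alternative 2 | triisopropyl[(5-methylhex-4-en-1-yn-1-yl)oxy]silane | CC(C)=CCC#CO[Si](C(C)C)(C(C)C)C(C)C
A6 | alternative 3 | 6-(methoxymethoxy)-2-[4-methoxy-2-(methoxymethoxy)phenyl]-5-(3-methylbut-2-enyl)benzofuran-3(2H)-one, racemic | O=C1C(c2ccc(OC)cc2OCOC)Oc2cc(OCOC)c(CC=C(C)C)cc21
A7 | alternative 3 | 7-(methoxymethoxy)-2,2-dimethyl-6-(3-methylbut-2-enyl)-4H-1,3-benzodioxin-4-one | COCOc1cc2OC(C)(C)OC(=O)c2cc1CC=C(C)C
A8 | alternative 3 | [4-methoxy-2-(methoxymethoxy)benzyl]diphenylsulfonium trifluoromethanesulfonate | COCOc1cc(OC)ccc1C[S+](c1ccccc1)c1ccccc1.[O-]S(=O)(=O)C(F)(F)F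
A9 | alternative 3 | diphenylsulfonium 2-[2-hydroxy-4-(methoxymethoxy)-5-(3-methylbut-2-enyl)phenyl]-1-[4-methoxy-2-(methoxymethoxy)phenyl]-2-oxoethylide | COCOc1cc(O)c(C(=O)[C-](c2ccc(OC)cc2OCOC)[S+](c2ccccc2)c2ccccc2)cc1CC=C(C)C
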